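You want to know how strongly the rate of making product in the flask responds to the charge of coupling partner at the moment 20% of the substrate has been converted.

- east: substrate 0.16 M; coupling partner 2 equiv; free catalyst 1 mol%; run made earlier
- flask: substrate 0.16 M; coupling partner 2.00 equiv; free catalyst 0.69 mol%

east run (percent of the substrate charged)

| time / min | product / % | substrate / % |
|---|---|---|
| 0.500 | 23 | 78 |
| 1.50 | 51 | 47 |
| 3.00 | 73 | 27 |
| 5.00 | 82 | 19 |

(each reading ± 1.5 percentage points)

- apparent order in coupling partner when 20% of the substrate are converted (percent change of the rate of making product for one percent more coupling partner charged)

- no earlier run changes the charge of free catalyst; that part of a forecast is a guess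
- no earlier run changes the charge of coupling partner; that part of a forecast is a guess

No run changes the partner charge, so the order must be read from the east run, where the partner falls by itself. I assume one partner is used per product. Over a window, let k be the pseudo-first-order slope of ln(substrate) and b the mean partner left, as a fraction of its charge. Between two windows, the order is n = ln(k ratio)/ln(b ratio).

The first east window gives k = 0.497 min⁻¹ at b = 0.943, and the second gives 0.507 min⁻¹ at 0.815. So n = −0.132, a rough reading under the scatter, but near zero. The last east window gives 0.176 min⁻¹ at 0.613, and against the first window n = 2.41.

The two ways part, and the late one cheats. The slope fell to 0.354 of its early value while the partner fell to 0.650, a smaller drop, and the early pair shows no such response to the partner, so I take it that something besides the partner fell too. My reckoning stays with the early pair: a small order. To carry the run to another loading, take the east slope up to 1.50 min per unit of catalyst loading, the specific slope κ = 50.3 min⁻¹.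

The forecast gave 0.6, within 0.1 to 1.05: “Saturation in the partner is also plausible for a catalytic cycle.” My early reading lies below the forecast's low end.

The flask gives an apparent order of 0.062, below the forecast's low end.

    coupling partner + free catalyst → catalyst intermediate A (k = 54.0 M⁻¹ s⁻¹)
    catalyst intermediate D ⇌ catalyst intermediate E (K = 15.0, k = 3.40 s⁻¹)
    catalyst intermediate B → spent catalyst (k = 0.0770 s⁻¹)
    substrate + catalyst intermediate C → catalyst intermediate D (k = 1100 M⁻¹ s⁻¹)
    catalyst intermediate E → free catalyst + product (k = 3.60 s⁻¹)
    catalyst intermediate A ⇌ catalyst intermediate B (K = 1.30, k = 4.00 s⁻¹)
    catalyst intermediate B ⇌ by-product + catalyst intermediate C (K = 0.130 M, k = 7.00 s⁻¹)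

In the flask at 1.50 min, later than the moment asked about, free catalyst, the form that meets the partner, stands at 2.55% of the catalyst charged, which is 6.00% of the forms not yet spent. At the flask's loading, κ gives a slope of 0.347 min⁻¹, which puts 20% conversion at 0.642 min. The flask reached it later, at 0.677 min.

Readings and results were computed with constants of no real substance; noise was put on by code.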